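**Plan**
- Retrosynthesis cuts, in this order: the interflavan C4–C8 bond (Friedel–Crafts); the C2–C3 bond of ring C of the upper unit (retro α-ketol 1,2-shift, back to a 2-aryl-2,3-dihydrobenzofuran); the C2–C3 bond of that five-membered ring (carbene C–H insertion); the benzylic ether O–CH2 bond.
- Forward: the ring A acetophenone is O-alkylated with the ring B benzyl unit, converted to an aryldiazoacetate and closed to the dihydrobenzofuran. C3 is hydroxylated and the ester taken to the α-hydroxy aldehyde, and ring expansion then gives ring C as a 3-hydroxychroman-4-one.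
- Reduction to the 3,4-diol, coupling at C8 of tetra-O-benzyl-(−)-epicatechin and hydrogenolysis finish the route.
- Enabling feature: flavan C3 carries oxygen and lies between C2 (on O1) and C4 (on C4a of ring A). At the C4-ketone level, ring C (O1–C2–C3–C4–C4a–C8a) is the α-ketol isomer of the five-membered ring O1–C2–C4–C4a–C8a bearing C3 as a formyl group on a carbinol carbon. The ortho O1 and para O7 donors of ring A make the C4 aryl ketone the thermodynamic sink.
- Stereochemistry: C2 from the chiral dirhodium carboxylate in the C–H insertion (kept through the shift); C3 by thermodynamic 2,3-trans equilibration in the key step; C4 by attack anti to the 3-OH; the lower unit from (−)-epicatechin.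

Key step: step 7

Assumption: the named dirhodium catalyst is taken to give the (2R,3S)-cis ester 8, in which the 2-aryl group has the spatial arrangement needed at C2 of the target (its mirror-image catalyst Rh2(R-PTTL)4 is used if the sense is opposite); the C3 descriptors of 8–11 are those of the expected major epimers and are immaterial because C3 is reset in step 7.

Step 1
Reactants: 1 1-[4-(benzyloxy)-2-hydroxyphenyl]ethan-1-one; 2 1-(benzyloxy)-4-(chloromethyl)benzene
Product: 3 1-[4-(benzyloxy)-2-{[4-(benzyloxy)phenyl]methoxy}phenyl]ethan-1-one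
Conditions: K2CO3, KI (cat.), DMF, 60 °C
Reagents that add atoms: none
Why: Williamson etherification: the phenoxide of 1 (its only acidic site) displaces the activated benzylic chloride of 2, iodide catalysis (Finkelstein exchange) compensating for the hydrogen-bonded ortho-hydroxy group; no stereocentre is formed.

Step 2
Reactants: 3 1-[4-(benzyloxy)-2-{[4-(benzyloxy)phenyl]methoxy}phenyl]ethan-1-one
Product: 5 methyl 2-[4-(benzyloxy)-2-{[4-(benzyloxy)phenyl]methoxy}phenyl]-2-oxoacetate, via arylglyoxylic acid 4 (not isolated)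
Conditions: SeO2, pyridine, 100 °C; filter, evaporate; then MeI, K2CO3, DMF, rt
Reagents that add atoms: selenium dioxide O=[Se]=O; iodomethane CI
Why: Riley oxidation with SeO2 in pyridine takes an aryl methyl ketone through the glyoxal to the arylglyoxylic acid without touching the aryl benzyl ethers, and alkylation of the carboxylate with MeI then gives the methyl ester; no stereocentre is formed.

Step 3
Reactants: 5 methyl 2-[4-(benzyloxy)-2-{[4-(benzyloxy)phenyl]methoxy}phenyl]-2-oxoacetate
Product: 7 methyl 2-[4-(benzyloxy)-2-{[4-(benzyloxy)phenyl]methoxy}phenyl]-2-diazoacetate, via tosylhydrazone 6 (not isolated)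
Conditions: TsNHNH2, MeOH, 60 °C; evaporate; then DBU, CH2Cl2, 0 °C to rt
Reagents that add atoms: 4-methylbenzenesulfonohydrazide Cc1ccc(cc1)S(=O)(=O)NN
Why: Condensation of the activated keto carbonyl with the sulfonyl hydrazide and base-induced loss of sulfinate from the acidic hydrazone (Bamford–Stevens reaction) is the standard entry to aryldiazoacetates; no stereocentre is formed.

Step 4
Reactants: 7 methyl 2-[4-(benzyloxy)-2-{[4-(benzyloxy)phenyl]methoxy}phenyl]-2-diazoacetate
Product: 8 methyl (2R,3S)-6-(benzyloxy)-2-[4-(benzyloxy)phenyl]-2,3-dihydro-1-benzofuran-3-carboxylate (cis)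
Conditions: Rh2(S-PTTL)4 = dirhodium tetrakis[N-phthaloyl-(S)-tert-leucinate] (1 mol %), toluene, −60 °C
Reagents that add atoms: none
Why: Intramolecular 1,5 C–H insertion of the donor/acceptor rhodium carbenoid into the benzylic ether C–H bond, which is activated by the ether oxygen and the 4-benzyloxyphenyl group, closes the dihydrofuran ring, and the chiral carboxylate ligands should distinguish the two enantiotopic benzylic hydrogens and so set C2 (the cis ester is expected, but C3 is reset later).

Step 5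
Reactants: 8 methyl (2R,3S)-6-(benzyloxy)-2-[4-(benzyloxy)phenyl]-2,3-dihydro-1-benzofuran-3-carboxylate
Product: 9 methyl (2S,3R)-6-(benzyloxy)-2-[4-(benzyloxy)phenyl]-3-hydroxy-2,3-dihydro-1-benzofuran-3-carboxylate
Conditions: KN(SiMe3)2, THF, −78 °C; then 3-phenyl-2-(phenylsulfonyl)oxaziridine, −78 °C; AcOH quench
Reagents that add atoms: 3-phenyl-2-(phenylsulfonyl)oxaziridine O=S(=O)(c1ccccc1)N1OC1c1ccccc1
Why: Davis oxidation of the potassium ester enolate by the N-sulfonyloxaziridine installs the tertiary hydroxyl, the oxidant being expected to approach anti to the C2 aryl group (the C3 configuration is immaterial for step 7), while C2, which is not acidic, is untouched in space (its descriptor changes from R to S only because the oxygenated C3 now outranks the aryl group).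

Step 6
Reactants: 9 methyl (2S,3R)-6-(benzyloxy)-2-[4-(benzyloxy)phenyl]-3-hydroxy-2,3-dihydro-1-benzofuran-3-carboxylate
Product: 10 (2S,3S)-6-(benzyloxy)-2-[4-(benzyloxy)phenyl]-3-(hydroxymethyl)-2,3-dihydro-1-benzofuran-3-ol
Conditions: LiAlH4, THF, 0 °C; aqueous NaOH work-up
Reagents that add atoms: none
Why: Hydride reduction of the ester by LiAlH4 gives the primary alcohol without affecting the ethers or either stereocentre.

Step 7
Reactants: 10 (2S,3S)-6-(benzyloxy)-2-[4-(benzyloxy)phenyl]-3-(hydroxymethyl)-2,3-dihydro-1-benzofuran-3-ol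
Product: 12 (2S,3S)-7-(benzyloxy)-2-[4-(benzyloxy)phenyl]-3-hydroxy-2,3-dihydro-4H-chromen-4-one (2,3-trans), via hydroxy aldehyde 11 (not isolated)
Conditions: SO3·pyridine, DMSO, i-Pr2NEt, CH2Cl2, 0 °C; aqueous work-up; then Al(O-t-Bu)3 (0.3 equiv), toluene, 40 °C
Reagents that add atoms: none
Why: Parikh–Doering oxidation of the neopentyl primary alcohol leaves the tertiary carbinol untouched and gives the non-enolisable α-hydroxy aldehyde 11, whose aluminium alkoxide holds the formyl oxygen in a five-membered O–Al–O chelate; in this chelate the ring bond C2–C3 migrates from the carbinol carbon to the formyl carbon while the carbinol becomes the ketone. The closest known reaction type is the α-ketol (acyloin) rearrangement used for one-carbon ring enlargement of 1-hydroxycycloalkanecarbaldehydes and of 17-hydroxy-20-keto steroids. Ring C is not closed by a new ring-forming bond: it arises by one-carbon enlargement of the five-membered ring O1–C2–C3–C3a–C7a, the formyl carbon being inserted between C2 and the old C3, which ends as the C4 ketone on C4a. C2 keeps its configuration because it is the migrating carbon (retention) and is never ionised or enolised, and the new C3 carbinol centre is set by thermodynamic control on aluminium (enolisation towards C3), which should leave the 2,3-trans isomer with both substituents equatorial. The selectivity needed is migration of C2 rather than of the aryl carbon C3a; the substrate secures the outcome because the alternative 4-hydroxy-3-ketone is an isomeric ketol that drains through the shared aluminium enediolate into the same product, whose C4 carbonyl is conjugated with the ortho O1 and para 7-benzyloxy donors of ring A and is therefore the thermodynamic sink, so that both C3 epimers of 11 also converge.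

Step 8
Reactants: 12 (2S,3S)-7-(benzyloxy)-2-[4-(benzyloxy)phenyl]-3-hydroxy-2,3-dihydro-4H-chromen-4-one
Product: 13 (2S,3R,4S)-7-(benzyloxy)-2-[4-(benzyloxy)phenyl]-3,4-dihydro-2H-chromene-3,4-diol
Conditions: NaBH4, THF/MeOH, 0 °C
Reagents that add atoms: none
Why: Borohydride reduction of the aryl ketone, expected to give mainly the 3,4-trans diol; the C4 configuration is immaterial because C4 is ionised in step 10.

Step 9
Reactants: 14 (−)-epicatechin, (2R,3R)-2-(3,4-dihydroxyphenyl)-3,4-dihydro-2H-chromene-3,5,7-triol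
Product: 15 (2R,3R)-5,7-bis(benzyloxy)-2-[3,4-bis(benzyloxy)phenyl]-3,4-dihydro-2H-chromen-3-ol
Conditions: BnBr (4.2 equiv), K2CO3, DMF, 0 °C to rt
Reagents that add atoms: benzyl bromide BrCc1ccccc1
Why: Williamson benzylation under carbonate conditions alkylates the four phenolic hydroxyls and leaves the far less acidic secondary 3-OH free; the stereocentres of the chiral-pool flavan are untouched.

Step 10
Reactants: 13 (2S,3R,4S)-7-(benzyloxy)-2-[4-(benzyloxy)phenyl]-3,4-dihydro-2H-chromene-3,4-diol; 15 (2R,3R)-5,7-bis(benzyloxy)-2-[3,4-bis(benzyloxy)phenyl]-3,4-dihydro-2H-chromen-3-ol (3 equiv)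
Product: 16 (2R,3R)-5,7-bis(benzyloxy)-8-{(2S,3R,4R)-7-(benzyloxy)-2-[4-(benzyloxy)phenyl]-3-hydroxy-3,4-dihydro-2H-chromen-4-yl}-2-[3,4-bis(benzyloxy)phenyl]-3,4-dihydro-2H-chromen-3-ol
Conditions: BF3·OEt2 (0.5 equiv), CH2Cl2, −20 to 0 °C
Reagents that add atoms: none
Why: Friedel–Crafts alkylation: BF3 ionises the C4 alcohol (loss of water) to a benzylic cation stabilised by O1 (ortho) and the 7-benzyloxy group (para), which is captured by C8 of the phloroglucinol-type ring of 15 (the preferred position of the tetrabenzyl ether, and far more nucleophilic than the resorcinol-type ring A of 13) from the face anti to the equatorial 3-OH, setting the 3,4-trans (4R) centre, the excess of 15 suppressing further alkylation.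

Step 11
Reactants: 16 (2R,3R)-5,7-bis(benzyloxy)-8-{(2S,3R,4R)-7-(benzyloxy)-2-[4-(benzyloxy)phenyl]-3-hydroxy-3,4-dihydro-2H-chromen-4-yl}-2-[3,4-bis(benzyloxy)phenyl]-3,4-dihydro-2H-chromen-3-ol
Product: 17 (2R,3R)-2-(3,4-dihydroxyphenyl)-8-[(2S,3R,4R)-3,7-dihydroxy-2-(4-hydroxyphenyl)-3,4-dihydro-2H-chromen-4-yl]-3,4-dihydro-2H-chromene-3,5,7-triol
Conditions: H2 (1 atm), Pd(OH)2/C, THF/MeOH, rt
Reagents that add atoms: none
Why: Hydrogenolysis of the six benzyl ethers over Pd(OH)2/C under neutral conditions, which should leave the cyclic benzylic C–O bonds and the interflavan C–C bond intact, gives the free hexaphenol without change at any stereocentre.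

**Compound list**
1 | 1-[4-(benzyloxy)-2-hydroxyphenyl]ethan-1-one | CC(=O)c1ccc(OCc2ccccc2)cc1O | starting material
2 | 1-(benzyloxy)-4-(chloromethyl)benzene | ClCc1ccc(OCc2ccccc2)cc1 | starting material
3 | 1-[4-(benzyloxy)-2-{[4-(benzyloxy)phenyl]methoxy}phenyl]ethan-1-one | CC(=O)c1ccc(OCc2ccccc2)cc1OCc1ccc(OCc2ccccc2)cc1 | intermediate
4 | 2-[4-(benzyloxy)-2-{[4-(benzyloxy)phenyl]methoxy}phenyl]-2-oxoacetic acid | OC(=O)C(=O)c1ccc(OCc2ccccc2)cc1OCc1ccc(OCc2ccccc2)cc1 | intermediate
5 | methyl 2-[4-(benzyloxy)-2-{[4-(benzyloxy)phenyl]methoxy}phenyl]-2-oxoacetate | COC(=O)C(=O)c1ccc(OCc2ccccc2)cc1OCc1ccc(OCc2ccccc2)cc1 | intermediate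
6 | methyl 2-[4-(benzyloxy)-2-{[4-(benzyloxy)phenyl]methoxy}phenyl]-2-[2-(4-methylbenzenesulfonyl)hydrazinylidene]acetate | COC(=O)C(=NNS(=O)(=O)c1ccc(C)cc1)c1ccc(OCc2ccccc2)cc1OCc1ccc(OCc2ccccc2)cc1 | intermediate
7 | methyl 2-[4-(benzyloxy)-2-{[4-(benzyloxy)phenyl]methoxy}phenyl]-2-diazoacetate | COC(=O)C(=[N+]=[N-])c1ccc(OCc2ccccc2)cc1OCc1ccc(OCc2ccccc2)cc1 | intermediate
8 | methyl (2R,3S)-6-(benzyloxy)-2-[4-(benzyloxy)phenyl]-2,3-dihydro-1-benzofuran-3-carboxylate (cis) | C(c1ccccc1)Oc1ccc(cc1)[C@@H]1Oc2cc(OCc3ccccc3)ccc2[C@@H]1C(=O)OC | intermediate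
9 | methyl (2S,3R)-6-(benzyloxy)-2-[4-(benzyloxy)phenyl]-3-hydroxy-2,3-dihydro-1-benzofuran-3-carboxylate | C(c1ccccc1)Oc1ccc(cc1)[C@@H]1Oc2cc(OCc3ccccc3)ccc2[C@]1(O)C(=O)OC | intermediate
10 | (2S,3S)-6-(benzyloxy)-2-[4-(benzyloxy)phenyl]-3-(hydroxymethyl)-2,3-dihydro-1-benzofuran-3-ol | C(c1ccccc1)Oc1ccc(cc1)[C@@H]1Oc2cc(OCc3ccccc3)ccc2[C@]1(O)CO | intermediate
11 | (2S,3R)-6-(benzyloxy)-2-[4-(benzyloxy)phenyl]-3-hydroxy-2,3-dihydro-1-benzofuran-3-carbaldehyde | C(c1ccccc1)Oc1ccc(cc1)[C@@H]1Oc2cc(OCc3ccccc3)ccc2[C@]1(O)C=O | intermediate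
12 | (2S,3S)-7-(benzyloxy)-2-[4-(benzyloxy)phenyl]-3-hydroxy-2,3-dihydro-4H-chromen-4-one | C(c1ccccc1)Oc1ccc(cc1)[C@@H]1Oc2cc(OCc3ccccc3)ccc2C(=O)[C@H]1O | intermediate
13 | (2S,3R,4S)-7-(benzyloxy)-2-[4-(benzyloxy)phenyl]-3,4-dihydro-2H-chromene-3,4-diol | C(c1ccccc1)Oc1ccc(cc1)[C@@H]1Oc2cc(OCc3ccccc3)ccc2[C@H](O)[C@H]1O | intermediate
14 | (−)-epicatechin, (2R,3R)-2-(3,4-dihydroxyphenyl)-3,4-dihydro-2H-chromene-3,5,7-triol | O[C@@H]1Cc2c(O)cc(O)cc2O[C@@H]1c1ccc(O)c(O)c1 | starting material
15 | (2R,3R)-5,7-bis(benzyloxy)-2-[3,4-bis(benzyloxy)phenyl]-3,4-dihydro-2H-chromen-3-ol | O[C@@H]1Cc2c(OCc3ccccc3)cc(OCc3ccccc3)cc2O[C@@H]1c1ccc(OCc2ccccc2)c(OCc2ccccc2)c1 | intermediate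
16 | (2R,3R)-5,7-bis(benzyloxy)-8-{(2S,3R,4R)-7-(benzyloxy)-2-[4-(benzyloxy)phenyl]-3-hydroxy-3,4-dihydro-2H-chromen-4-yl}-2-[3,4-bis(benzyloxy)phenyl]-3,4-dihydro-2H-chromen-3-ol | C(c1ccccc1)Oc1ccc([C@@H]2Oc3cc(OCc4ccccc4)ccc3[C@H](c3c(OCc4ccccc4)cc(OCc4ccccc4)c4c3O[C@H](c3ccc(OCc5ccccc5)c(OCc5ccccc5)c3)[C@H](O)C4)[C@H]2O)cc1 | intermediate
17 | (2R,3R)-2-(3,4-dihydroxyphenyl)-8-[(2S,3R,4R)-3,7-dihydroxy-2-(4-hydroxyphenyl)-3,4-dihydro-2H-chromen-4-yl]-3,4-dihydro-2H-chromene-3,5,7-triol | Oc1ccc([C@@H]2Oc3cc(O)ccc3[C@H](c3c(O)cc(O)c4c3O[C@H](c3ccc(O)c(O)c3)[C@H](O)C4)[C@H]2O)cc1 | target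

**Step count and risks**
Total steps: 11. Longest linear sequence: 10 steps (steps 1–8, 10, 11); step 9 prepares the lower unit.

Steps most likely to fail:

1. Step 7. On aluminium the hydroxy aldehyde may be diverted in three ways: hydride transfer between two aldehyde molecules (Tishchenko-type ester formation); migration of the aryl carbon C3a followed by enolisation towards C2, which would erode the C2 configuration; or β-elimination of the ring oxygen from the product enediolate, with re-closure to a five-membered hemiketal. The fallback runs the shift on the silyl ether, where no alkoxide or enediolate exists during the migration. It sets out from 11: silylation (Me3SiOTf, 2,6-lutidine, CH2Cl2, −78 °C) should give (2S,3R)-6-(benzyloxy)-2-[4-(benzyloxy)phenyl]-3-[(trimethylsilyl)oxy]-2,3-dihydro-1-benzofuran-3-carbaldehyde F1. A Lewis-acid-promoted 1,2-shift of this siloxy aldehyde (Me2AlCl, CH2Cl2, −78 °C) should give (2S,3S)-7-(benzyloxy)-2-[4-(benzyloxy)phenyl]-3-[(trimethylsilyl)oxy]-2,3-dihydro-4H-chromen-4-one F2. Brief treatment with K2CO3 in MeOH at 0 °C removes the silyl group and equilibrates C3 to the trans relation, coming back to the route at 12.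

2. Step 10. Ionisation of the 5-deoxy benzylic alcohol may be slow and call for stronger acid, under which attack at C6 of 15, attack syn to the 3-OH, or a second alkylation of the product could compete.

3. Step 5. The ester enolate may expel the ring oxygen (β-elimination, with scrambling of C2 on re-closure) or add to the sulfonimine by-product instead of being oxidised. The fallback oxidises at the aldehyde level through a silyl enol ether, without an ester enolate. It sets out from 8: i-Bu2AlH (toluene, −78 °C) should give (2R,3S)-6-(benzyloxy)-2-[4-(benzyloxy)phenyl]-2,3-dihydro-1-benzofuran-3-carbaldehyde F3, whose C3 centre is removed in the next operation. Et3SiOTf and Et3N (CH2Cl2, 0 °C) should give (2S)-6-(benzyloxy)-2-[4-(benzyloxy)phenyl]-3-{[(triethylsilyl)oxy]methylidene}-2,3-dihydro-1-benzofuran F4. Dimethyldioxirane (acetone, −40 °C; Rubottom oxidation with silyl transfer, attack anti to the C2 aryl group) should give (2S,3R)-6-(benzyloxy)-2-[4-(benzyloxy)phenyl]-3-[(triethylsilyl)oxy]-2,3-dihydro-1-benzofuran-3-carbaldehyde F5. HF·pyridine (THF, 0 °C) removes the silyl group and comes back to the route at 11, which then enters the aluminium alkoxide stage of step 7.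

Further compounds
F1 | step 7 | (2S,3R)-6-(benzyloxy)-2-[4-(benzyloxy)phenyl]-3-[(trimethylsilyl)oxy]-2,3-dihydro-1-benzofuran-3-carbaldehyde | C(c1ccccc1)Oc1ccc(cc1)[C@@H]1Oc2cc(OCc3ccccc3)ccc2[C@]1(O[Si](C)(C)C)C=O
F2 | step 7 | (2S,3S)-7-(benzyloxy)-2-[4-(benzyloxy)phenyl]-3-[(trimethylsilyl)oxy]-2,3-dihydro-4H-chromen-4-one | C(c1ccccc1)Oc1ccc(cc1)[C@@H]1Oc2cc(OCc3ccccc3)ccc2C(=O)[C@H]1O[Si](C)(C)C
F3 | step 5 | (2R,3S)-6-(benzyloxy)-2-[4-(benzyloxy)phenyl]-2,3-dihydro-1-benzofuran-3-carbaldehyde | C(c1ccccc1)Oc1ccc(cc1)[C@@H]1Oc2cc(OCc3ccccc3)ccc2[C@@H]1C=O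
F4 | step 5 | (2S)-6-(benzyloxy)-2-[4-(benzyloxy)phenyl]-3-{[(triethylsilyl)oxy]methylidene}-2,3-dihydro-1-benzofuran | C(c1ccccc1)Oc1ccc(cc1)[C@@H]1Oc2cc(OCc3ccccc3)ccc2C1=CO[Si](CC)(CC)CC
F5 | step 5 | (2S,3R)-6-(benzyloxy)-2-[4-(benzyloxy)phenyl]-3-[(triethylsilyl)oxy]-2,3-dihydro-1-benzofuran-3-carbaldehyde | C(c1ccccc1)Oc1ccc(cc1)[C@@H]1Oc2cc(OCc3ccccc3)ccc2[C@]1(O[Si](CC)(CC)CC)C=O
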